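The data were computed for an exercise, noise included.

Begin with a division: oak's charge over cedar's gives 2.00 for Sub and 1.98 for Rgt, so oak holds about twice cedar's Sub and Rgt on the same 0.0400 M of Cat. Decide from this whether oak is worth its Sub, and for that, find how far past cedar's share oak gets in 6.2 min.

the same everywhere: Cat 0.0400 M
- elm: Sub 0.800 M; Rgt 0.640 M
- ash: Sub 0.800 M; Rgt 0.640 M; Prd 0.240 M
- larch: Sub 0.400 M; Rgt 0.640 M
- cedar: Sub 0.800 M; Rgt 0.960 M
- oak: Sub 1.60 M; Rgt 1.90 M; time 6.2 min

| elm run: time / min | elm run: [Prd] / M | ash run: time / min | ash run: [Prd] / M | larch run: time / min | larch run: [Prd] / M | cedar run: time / min | cedar run: [Prd] / M |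
|---|---|---|---|---|---|---|---|
| 0.47 | 0.048 | 0.47 | 0.292 | 0.47 | 0.015 | 0.47 | 0.059 |
| 1.4 | 0.116 | 1.4 | 0.361 | 1.4 | 0.068 | 1.4 | 0.166 |
| 2.7 | 0.199 | 2.7 | 0.438 | 2.7 | 0.127 | 2.7 | 0.268 |
| 4.3 | 0.268 | 4.3 | 0.501 | 4.3 | 0.188 | 4.3 | 0.363 |
| 6.2 | 0.328 | 6.2 | 0.568 | 6.2 | 0.220 | 6.2 | 0.432 |

(each reading ± 0.004 M)

- the exponent of [Sub] in the starting rate at the charge of the elm run (at the point where two percent of the Sub have become Prd) (one fixed amount of Prd, the same in the runs compared)
- the exponent of [Rgt] in the starting rate at the charge of the elm run (at the point where two percent of the Sub have become Prd)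
- Prd in the oak run at 6.2 min, as a share of the Sub charged

- Overall: Sub + Rgt -> Prd, with Cat as catalyst.
- Constant volume, constant temperature.
- "The second partner" is Rgt.
- An order is taken over about fifteen percent of the charge, up and down.

Read the shares of Sub turned at 6.2 min: elm 41.0%, larch 55.0%, cedar 54.0%. Ash, less its added Prd, stands at 328 mM against elm's 0.328 M, the same within the scatter, so leave Prd out of the reckoning.

Now replace each curve by its mean, the Prd made by 6.2 min divided by that time. Elm over larch gives a whole-run exponent for Sub of 0.576, and cedar over elm gives one for Rgt of 0.679. Call the stretch how many times faster one flask's shares run than another's at the same Cat: the Sub ratio raised to one less than the Sub exponent, times the Rgt ratio raised to its exponent. For oak over cedar the stretch is 1.19.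

So oak at 6.2 min stands where cedar stands at 7.35 min. Cedar's readings end at 6.2 min, so extend them with the mean slope of their last interval, 0.0363 M min⁻¹. That adds 5.21% of the Sub and puts oak at 59.2%. Check the error: the interval before had a slope of 0.0594 M min⁻¹, steeper than the last, so the straight extension may lean high, but it carries 5.21% of the Sub against the 54.0% read in cedar. Run oak as written, and budget for 59.2%.

The forecast gives 0.6 for Sub, 0.95 for Rgt and 68% for oak: “That is 67–72% of the Sub charged, and I take about 68%.” That stands 8.8 percentage points above my figure, and its exponents are for the start, mine for whole runs.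

    Cat + Sub → X + Byp (7.080 M⁻¹ min⁻¹)
    X + Rgt → Prd + Cat (1.902 M⁻¹ min⁻¹)
    Sub + Rgt → Prd (0.1476 M⁻¹ min⁻¹)
    2 Rgt → E (0.07560 M⁻¹ min⁻¹)

Oak gives 60.1%, 0.90 points above my figure, with starting exponents of 0.81 for Sub and 0.88 for Rgt. The stretch of cedar over elm is 1.32, while the simulated times to a quarter, 2.69 min in elm and 1.73 min in cedar, give 1.55, more than the stretch. At oak's start, Sub + Rgt made Prd at 0.449 M min⁻¹ while 2 Rgt → E took Rgt at 0.546 M min⁻¹, faster. In that same moment Cat went to X at 11.3 min⁻¹, faster than X returned at 3.61 min⁻¹.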